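The plan rests on disconnecting the bond between the two adjacent quaternary carbons of the cyclopentane: C1 (CH3, CH2C(=O) arm) and C2 (CH3, 4-methylpent-3-enoyl). The acyl carbon on C2 and the CH2 on C1 are cis, so they can be joined as carbonyl and α-carbon of a cyclobutanone fused to the five-membered ring. An intramolecular keteniminium–alkene [2+2] cycloaddition of an acyclic alkenyl amide of twofold-symmetric trans-2,5-dimethylpyrrolidine of the appropriate handedness therefore closes the cyclopentane at C1–C2 and sets both quaternary centres, cis and in absolute sense, in one operation. Prenyl addition and strain-driven retro-aldol opening of the cyclobutane then unveil the 1,5-dicarbonyl, and an α-selective allylbarium addition attaches the aryl chain.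

Key step: step 3

The auxiliary enantiomer that leads to the (1R,5R)-ketone is the one used (tether folding over the face of the C=N+ unit that is not flanked by a ring methyl); both enantiomers of the amine are equally available.

Step 1
Reactants: 1 trans-2,5-dimethylpyrrolidine; 2 propanoyl chloride
Product: 3 1-(trans-2,5-dimethylpyrrolidin-1-yl)propan-1-one
Conditions: aq. NaOH, CH2Cl2, 0 °C to rt
Reagents that add atoms: none
Why: Schotten–Baumann N-acylation of a secondary amine by an acid chloride is fast and leaves the two auxiliary stereocentres untouched.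

Step 2
Reactants: 3 1-(trans-2,5-dimethylpyrrolidin-1-yl)propan-1-one; 4 5-bromo-2-methylpent-1-ene
Product: 6 (2RS)-1-(trans-2,5-dimethylpyrrolidin-1-yl)-2,6-dimethylhept-6-en-1-one, via lithium enolate 5 (not isolated)
Conditions: LiN(i-Pr)2, THF, −78 °C; then 4, DMPU, −78 °C to rt
Reagents that add atoms: none
Why: Alkylation of the lithium enolate of a tertiary amide with a primary bromide (amide enolate alkylation) is reliable, and the new α-stereocentre needs no control because step 3 turns this carbon into the sp2 terminus of the keteniminium ion.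

Step 3
Reactants: 6 (2RS)-1-(trans-2,5-dimethylpyrrolidin-1-yl)-2,6-dimethylhept-6-en-1-one
Product: 9 (1R,5R)-1,5-dimethylbicyclo[3.2.0]heptan-6-one, via keteniminium triflate 7 (not isolated), via cyclobutaniminium triflate 8 (not isolated)
Conditions: Tf2O, 2,4,6-collidine, ClCH2CH2Cl, 0 °C then reflux; then aq. NaHCO3, rt
Reagents that add atoms: water, O
Why: O-Triflation of the amide and loss of the α-proton give keteniminium ion 7, whose electrophilic central carbon is attacked by the CH2 terminus of the 1,1-disubstituted alkene so that positive charge builds on the tertiary carbon, onto which the enamine α-carbon then collapses to form the C1–C5 bond of 9 (the C1–C2 bond of the cyclopentane in 28). The closest known reaction type is the intramolecular keteniminium–alkene [2+2] cycloaddition of ω-alkenyl amides activated by Tf2O and a pyridine base, including variants steered by chiral pyrrolidine auxiliaries. The cyclopentane closes through C1–C5 across the three-carbon tether with both reacting π bonds exocyclic to it, and the cyclobutane closes at the same time through C6–C7 and C1–C5 in the fused mode, the only one the short tether allows. Both quaternary centres arise together: their cis relation is enforced by the cis ring fusion of a bicyclo[3.2.0]heptane, and their absolute sense comes from the trans-2,5-dimethylpyrrolidine, which by its twofold symmetry gives a single keteniminium geometry and leaves the alkene to fold over the face of the C=N+ bond not blocked by the neighbouring ring methyl. The step needs fused rather than bridged regiochemistry, secured by the Markovnikov polarisation of the alkene toward the tertiary carbon, and it needs facial selectivity, which rests on the auxiliary alone. Hydrolysis of iminium salt 8 then releases ketone 9 and returns the amine for reuse.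

Step 4
Reactants: 9 (1R,5R)-1,5-dimethylbicyclo[3.2.0]heptan-6-one
Product: 12 (1R,5R)-7-(dimethoxymethyl)-1,5-dimethylbicyclo[3.2.0]heptan-6-one (both C7 epimers), via lithium enolate 10 (not isolated), via silyl enol ether 11 (not isolated)
Conditions: LiN(i-Pr)2, Me3SiCl, THF, −78 °C; solvent change to CH2Cl2; HC(OMe)3, Me3SiOTf (cat.), −78 °C
Reagents that add atoms: trimethyl orthoformate, COC(OC)OC
Why: Deprotonation can take place only at C7 because C5 is quaternary, and the derived silyl enol ether adds to the dimethoxycarbenium ion released from the orthoformate (Mukaiyama-type alkylation with an orthoester), the configuration of C7 being of no consequence since this carbon becomes CH2 again in step 5.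

Step 5
Reactants: 12 (1R,5R)-7-(dimethoxymethyl)-1,5-dimethylbicyclo[3.2.0]heptan-6-one; 13 1-chloro-3-methylbut-2-ene
Product: 17 2-[(1R,2R)-1,2-dimethyl-2-(4-methylpent-3-enoyl)cyclopentyl]acetaldehyde, via prenylbarium chloride 14 (not isolated), via cyclobutanol 15 (not isolated), via hydroxy aldehyde 16 (not isolated)
Conditions: BaI2, lithium biphenylide LiC12H10, THF, rt (activated barium); 13, −78 °C; then 12, −78 °C; then 1 M aq. HCl, THF, 0 °C to rt
Reagents that add atoms: water, O
Why: Allylic barium reagents transfer the allyl unit through the unsubstituted α-terminus and add readily to the strained cyclobutanone (1,2-addition), after which acid unmasks a 2-formylcyclobutanol that opens by retro-aldol cleavage of C6–C7, the fragmentation stage of a de Mayo sequence driven by release of ring strain, so that the ketone and the CH2CHO arm appear cis on the ring with the two quaternary centres untouched and the carbinol and C7 configurations erased.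

Step 6
Reactants: 18 4-methoxy-3-methylphenol
Product: 19 (4-methoxy-3-methylphenoxy)tri(propan-2-yl)silane
Conditions: i-Pr3SiCl, imidazole, DMF, rt
Reagents that add atoms: triisopropylsilyl chloride, CC(C)[Si](Cl)(C(C)C)C(C)C
Why: Silylation of the phenol (silyl ether formation) installs a bulky group that survives organolithium and organobarium reagents and is a poor director of metalation.

Step 7
Reactants: 19 (4-methoxy-3-methylphenoxy)tri(propan-2-yl)silane; 20 1-bromo-3-methylbut-2-ene
Product: 22 [4-methoxy-3-methyl-5-(3-methylbut-2-en-1-yl)phenoxy]tri(propan-2-yl)silane, via aryllithium 21 (not isolated)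
Conditions: n-BuLi, TMEDA, Et2O, 0 °C to rt; then CuBr·SMe2 (cat.), 20, THF, −78 °C to rt
Reagents that add atoms: none
Why: Directed ortho-metalation takes place next to the methoxy group at its only free ortho position, the bulky silyloxy group being a much weaker director, and copper-catalysed allylic substitution of the aryllithium on prenyl bromide gives the linear prenyl arene.

Step 8
Reactants: 22 [4-methoxy-3-methyl-5-(3-methylbut-2-en-1-yl)phenoxy]tri(propan-2-yl)silane
Product: 23 (2E)-4-[2-methoxy-3-methyl-5-(triisopropylsilyloxy)phenyl]-2-methylbut-2-en-1-ol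
Conditions: SeO2 (cat.), t-BuOOH, CH2Cl2, 0 °C to rt
Reagents that add atoms: tert-butyl hydroperoxide, CC(C)(C)OO
Why: Riley allylic oxidation (ene reaction followed by a [2,3]-sigmatropic shift) attacks the more substituted alkene terminus and selects the (E)-methyl group, which fixes the E geometry of the trisubstituted alkene.

Step 9
Reactants: 23 (2E)-4-[2-methoxy-3-methyl-5-(triisopropylsilyloxy)phenyl]-2-methylbut-2-en-1-ol
Product: 24 {3-[(2E)-4-chloro-3-methylbut-2-en-1-yl]-4-methoxy-5-methylphenoxy}tri(propan-2-yl)silane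
Conditions: PPh3, CCl4, MeCN, rt
Reagents that add atoms: tetrachloromethane, ClC(Cl)(Cl)Cl
Why: The Appel reaction converts the primary allylic alcohol into the chloride under neutral conditions by direct displacement, which keeps the position and the E geometry of the double bond.

Step 10
Reactants: 24 {3-[(2E)-4-chloro-3-methylbut-2-en-1-yl]-4-methoxy-5-methylphenoxy}tri(propan-2-yl)silane; 17 2-[(1R,2R)-1,2-dimethyl-2-(4-methylpent-3-enoyl)cyclopentyl]acetaldehyde
Product: 26 1-[(1R,2R)-2-{(4E)-2-hydroxy-6-[2-methoxy-3-methyl-5-(triisopropylsilyloxy)phenyl]-4-methylhex-4-en-1-yl}-1,2-dimethylcyclopentyl]-4-methylpent-3-en-1-one (both carbinol epimers), via allylbarium chloride 25 (not isolated)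
Conditions: BaI2, lithium biphenylide LiC12H10, THF, rt (activated barium); 24, −78 °C; then 17, −78 °C; aq. NH4Cl
Reagents that add atoms: none
Why: Allylic barium reagents formed at −78 °C keep their double-bond geometry and add through the unsubstituted α-carbon (carbonyl allylation), the unhindered aldehyde reacting far faster than the ketone flanked by a quaternary carbon, and the new carbinol centre is formed without control because step 11 removes it.

Step 11
Reactants: 26 1-[(1R,2R)-2-{(4E)-2-hydroxy-6-[2-methoxy-3-methyl-5-(triisopropylsilyloxy)phenyl]-4-methylhex-4-en-1-yl}-1,2-dimethylcyclopentyl]-4-methylpent-3-en-1-one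
Product: 27 1-[(1R,2R)-2-{(4E)-6-[2-methoxy-3-methyl-5-(triisopropylsilyloxy)phenyl]-4-methyl-2-oxohex-4-en-1-yl}-1,2-dimethylcyclopentyl]-4-methylpent-3-en-1-one
Conditions: Dess–Martin periodinane, pyridine, CH2Cl2, 0 °C to rt
Reagents that add atoms: none
Why: Dess–Martin oxidation of the secondary homoallylic alcohol under buffered, non-basic conditions should give the β,γ-unsaturated ketone without moving the double bond into conjugation and without enolising either ketone.

Step 12
Reactants: 27 1-[(1R,2R)-2-{(4E)-6-[2-methoxy-3-methyl-5-(triisopropylsilyloxy)phenyl]-4-methyl-2-oxohex-4-en-1-yl}-1,2-dimethylcyclopentyl]-4-methylpent-3-en-1-one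
Product: 28 1-[(1R,2R)-2-[(4E)-6-(5-hydroxy-2-methoxy-3-methylphenyl)-4-methyl-2-oxohex-4-en-1-yl]-1,2-dimethylcyclopentyl]-4-methylpent-3-en-1-one
Conditions: Bu4NF, AcOH, THF, 0 °C
Reagents that add atoms: none
Why: Fluoride cleaves the aryl silyl ether (desilylation) while acetic acid protonates the phenoxide at once, so that neither the skipped enones isomerise nor the 1,5-diketone undergoes aldol closure.

Compound list

1 | trans-2,5-dimethylpyrrolidine (one enantiomer; configuration of the auxiliary not encoded in the SMILES of 1, 3 and 5–8) | CC1CCC(C)N1 | starting material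
2 | propanoyl chloride | CCC(=O)Cl | starting material
3 | 1-(trans-2,5-dimethylpyrrolidin-1-yl)propan-1-one | CCC(=O)N1C(C)CCC1C | intermediate
4 | 5-bromo-2-methylpent-1-ene | C=C(C)CCCBr | starting material
5 | lithium enolate of 3 (geometry not specified) | CC=C(O[Li])N1C(C)CCC1C | intermediate
6 | (2RS)-1-(trans-2,5-dimethylpyrrolidin-1-yl)-2,6-dimethylhept-6-en-1-one | C=C(C)CCCC(C)C(=O)N1C(C)CCC1C | intermediate
7 | trans-1-(2,6-dimethylhepta-1,6-dien-1-ylidene)-2,5-dimethylpyrrolidinium triflate (keteniminium salt) | C=C(C)CCCC(C)=C=[N+]1C(C)CCC1C.[O-]S(=O)(=O)C(F)(F)F | intermediate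
8 | trans-1-[(1R,5R)-1,5-dimethylbicyclo[3.2.0]heptan-6-ylidene]-2,5-dimethylpyrrolidinium triflate | [N+]1(=C2C[C@@]3(C)CCC[C@@]23C)C(C)CCC1C.[O-]S(=O)(=O)C(F)(F)F | intermediate
9 | (1R,5R)-1,5-dimethylbicyclo[3.2.0]heptan-6-one | O=C1C[C@@]2(C)CCC[C@@]12C | intermediate
10 | lithium enolate of 9 | [Li]OC1=C[C@@]2(C)CCC[C@@]12C | intermediate
11 | [(1R,5R)-1,5-dimethylbicyclo[3.2.0]hept-6-en-6-yl]oxy(trimethyl)silane | C[Si](C)(C)OC1=C[C@@]2(C)CCC[C@@]12C | intermediate
12 | (1R,5R)-7-(dimethoxymethyl)-1,5-dimethylbicyclo[3.2.0]heptan-6-one (both C7 epimers) | O=C1C(C(OC)OC)[C@@]2(C)CCC[C@@]12C | intermediate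
13 | 1-chloro-3-methylbut-2-ene | CC(C)=CCCl | starting material
14 | (3-methylbut-2-en-1-yl)barium chloride | CC(C)=CC[Ba]Cl | intermediate
15 | (1R,5R)-7-(dimethoxymethyl)-1,5-dimethyl-6-(3-methylbut-2-en-1-yl)bicyclo[3.2.0]heptan-6-ol (C6/C7 mixture) | OC1(CC=C(C)C)C(C(OC)OC)[C@@]2(C)CCC[C@@]12C | intermediate
16 | (1R,5R)-6-hydroxy-1,5-dimethyl-6-(3-methylbut-2-en-1-yl)bicyclo[3.2.0]heptane-7-carbaldehyde (C6/C7 mixture) | OC1(CC=C(C)C)C(C=O)[C@@]2(C)CCC[C@@]12C | intermediate
17 | 2-[(1R,2R)-1,2-dimethyl-2-(4-methylpent-3-enoyl)cyclopentyl]acetaldehyde | O=CC[C@@]1(C)CCC[C@@]1(C)C(=O)CC=C(C)C | intermediate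
18 | 4-methoxy-3-methylphenol | COc1ccc(O)cc1C | starting material
19 | (4-methoxy-3-methylphenoxy)tri(propan-2-yl)silane | COc1ccc(O[Si](C(C)C)(C(C)C)C(C)C)cc1C | intermediate
20 | 1-bromo-3-methylbut-2-ene | CC(C)=CCBr | starting material
21 | [2-methoxy-3-methyl-5-(triisopropylsilyloxy)phenyl]lithium | COc1c(C)cc(O[Si](C(C)C)(C(C)C)C(C)C)cc1[Li] | intermediate
22 | [4-methoxy-3-methyl-5-(3-methylbut-2-en-1-yl)phenoxy]tri(propan-2-yl)silane | COc1c(C)cc(O[Si](C(C)C)(C(C)C)C(C)C)cc1CC=C(C)C | intermediate
23 | (2E)-4-[2-methoxy-3-methyl-5-(triisopropylsilyloxy)phenyl]-2-methylbut-2-en-1-ol | COc1c(C)cc(O[Si](C(C)C)(C(C)C)C(C)C)cc1C/C=C(\C)CO | intermediate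
24 | {3-[(2E)-4-chloro-3-methylbut-2-en-1-yl]-4-methoxy-5-methylphenoxy}tri(propan-2-yl)silane | COc1c(C)cc(O[Si](C(C)C)(C(C)C)C(C)C)cc1C/C=C(\C)CCl | intermediate
25 | {(2E)-4-[2-methoxy-3-methyl-5-(triisopropylsilyloxy)phenyl]-2-methylbut-2-en-1-yl}barium chloride | COc1c(C)cc(O[Si](C(C)C)(C(C)C)C(C)C)cc1C/C=C(\C)C[Ba]Cl | intermediate
26 | 1-[(1R,2R)-2-{(4E)-2-hydroxy-6-[2-methoxy-3-methyl-5-(triisopropylsilyloxy)phenyl]-4-methylhex-4-en-1-yl}-1,2-dimethylcyclopentyl]-4-methylpent-3-en-1-one (both carbinol epimers) | COc1c(C)cc(O[Si](C(C)C)(C(C)C)C(C)C)cc1C/C=C(\C)CC(O)C[C@@]1(C)CCC[C@@]1(C)C(=O)CC=C(C)C | intermediate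
27 | 1-[(1R,2R)-2-{(4E)-6-[2-methoxy-3-methyl-5-(triisopropylsilyloxy)phenyl]-4-methyl-2-oxohex-4-en-1-yl}-1,2-dimethylcyclopentyl]-4-methylpent-3-en-1-one | COc1c(C)cc(O[Si](C(C)C)(C(C)C)C(C)C)cc1C/C=C(\C)CC(=O)C[C@@]1(C)CCC[C@@]1(C)C(=O)CC=C(C)C | intermediate
28 | 1-[(1R,2R)-2-[(4E)-6-(5-hydroxy-2-methoxy-3-methylphenyl)-4-methyl-2-oxohex-4-en-1-yl]-1,2-dimethylcyclopentyl]-4-methylpent-3-en-1-one | COc1c(C)cc(O)cc1C/C=C(\C)CC(=O)C[C@@]1(C)CCC[C@@]1(C)C(=O)CC=C(C)C | target

Total step count: 12. Longest linear sequence: 8 steps (steps 1–5, then 10–12); the arene branch (steps 6–9) joins at step 10.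

Steps most likely to fail

Step 3. The tether may fold over either face of the keteniminium ion with too little discrimination, or the developing tertiary cation may lose a proton instead of closing, so that the ketone would form in low enantiomeric purity or in low amount. The fallback sets out from 4 and comes back at 9. Alkylation of dilithiated propanoic acid with 4 would give 2,6-dimethylhept-6-enoic acid F1. SOCl2 would convert it into 2,6-dimethylhept-6-enoyl chloride F2. Et3N in refluxing toluene would generate 2,6-dimethylhepta-1,6-dien-1-one F3, the free ketene, which closes by the thermal intramolecular ketene–alkene [2+2] cycloaddition to racemic cis-1,5-dimethylbicyclo[3.2.0]heptan-6-one F4. Preparative chromatography on a chiral stationary phase would then deliver the (1R,5R)-enantiomer 9.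

Step 5. The basic organobarium reagent may enolise 12 with loss of methoxide, or transfer the prenyl group through its substituted terminus, and the acid stage may dehydrate the aldol instead of fragmenting it. The fallback sets out from 12 and comes back at 17. Allylmagnesium bromide with CeCl3, which poses no regiochemical question and suppresses enolisation, would give (1R,5R)-7-(dimethoxymethyl)-1,5-dimethyl-6-(prop-2-en-1-yl)bicyclo[3.2.0]heptan-6-ol F5. Aqueous HCl would hydrolyse the acetal to (1R,5R)-6-hydroxy-1,5-dimethyl-6-(prop-2-en-1-yl)bicyclo[3.2.0]heptane-7-carbaldehyde F6, which opens by the same retro-aldol cleavage to 2-[(1R,2R)-2-(but-3-enoyl)-1,2-dimethylcyclopentyl]acetaldehyde F7. Cross-metathesis with 2-methylbut-2-ene under the second-generation Grubbs catalyst (H2IMes)(PCy3)Cl2Ru=CHPh would turn the allyl into the prenyl group and return to 17.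

Step 10. The allylbarium reagent may react through its substituted γ-carbon, lose its E geometry before it is trapped, or attack the ketone of 17. The fallback sets out from 24 and comes back at 27, bypassing 26. PhSO2Na would displace the chloride to give triisopropyl{4-methoxy-3-methyl-5-[(2E)-3-methyl-4-(phenylsulfonyl)but-2-en-1-yl]phenoxy}silane F8. Its α-lithio derivative (n-BuLi, −78 °C) would add to the aldehyde of 17 through the sulfonyl-bearing carbon to give 1-[(1R,2R)-2-{(4E)-2-hydroxy-6-[2-methoxy-3-methyl-5-(triisopropylsilyloxy)phenyl]-4-methyl-3-(phenylsulfonyl)hex-4-en-1-yl}-1,2-dimethylcyclopentyl]-4-methylpent-3-en-1-one F9. Dess–Martin oxidation would give 1-[(1R,2R)-2-{(4E)-6-[2-methoxy-3-methyl-5-(triisopropylsilyloxy)phenyl]-4-methyl-2-oxo-3-(phenylsulfonyl)hex-4-en-1-yl}-1,2-dimethylcyclopentyl]-4-methylpent-3-en-1-one F10. SmI2 in THF/MeOH at −78 °C would remove the sulfonyl group reductively and return to 27.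

Further compounds

F1 | step 3 | 2,6-dimethylhept-6-enoic acid (racemic) | C=C(C)CCCC(C)C(=O)O
F2 | step 3 | 2,6-dimethylhept-6-enoyl chloride (racemic) | C=C(C)CCCC(C)C(=O)Cl
F3 | step 3 | 2,6-dimethylhepta-1,6-dien-1-one | C=C(C)CCCC(C)=C=O
F4 | step 3 | racemic cis-1,5-dimethylbicyclo[3.2.0]heptan-6-one | O=C1C[C@@]2(C)CCC[C@@]12C.O=C1C[C@]2(C)CCC[C@]12C
F5 | step 5 | (1R,5R)-7-(dimethoxymethyl)-1,5-dimethyl-6-(prop-2-en-1-yl)bicyclo[3.2.0]heptan-6-ol | OC1(CC=C)C(C(OC)OC)[C@@]2(C)CCC[C@@]12C
F6 | step 5 | (1R,5R)-6-hydroxy-1,5-dimethyl-6-(prop-2-en-1-yl)bicyclo[3.2.0]heptane-7-carbaldehyde | OC1(CC=C)C(C=O)[C@@]2(C)CCC[C@@]12C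
F7 | step 5 | 2-[(1R,2R)-2-(but-3-enoyl)-1,2-dimethylcyclopentyl]acetaldehyde | O=CC[C@@]1(C)CCC[C@@]1(C)C(=O)CC=C
F8 | step 10 | triisopropyl{4-methoxy-3-methyl-5-[(2E)-3-methyl-4-(phenylsulfonyl)but-2-en-1-yl]phenoxy}silane | COc1c(C)cc(O[Si](C(C)C)(C(C)C)C(C)C)cc1C/C=C(\C)CS(=O)(=O)c1ccccc1
F9 | step 10 | 1-[(1R,2R)-2-{(4E)-2-hydroxy-6-[2-methoxy-3-methyl-5-(triisopropylsilyloxy)phenyl]-4-methyl-3-(phenylsulfonyl)hex-4-en-1-yl}-1,2-dimethylcyclopentyl]-4-methylpent-3-en-1-one | COc1c(C)cc(O[Si](C(C)C)(C(C)C)C(C)C)cc1C/C=C(\C)C(C(O)C[C@@]1(C)CCC[C@@]1(C)C(=O)CC=C(C)C)S(=O)(=O)c1ccccc1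
F10 | step 10 | 1-[(1R,2R)-2-{(4E)-6-[2-methoxy-3-methyl-5-(triisopropylsilyloxy)phenyl]-4-methyl-2-oxo-3-(phenylsulfonyl)hex-4-en-1-yl}-1,2-dimethylcyclopentyl]-4-methylpent-3-en-1-one | COc1c(C)cc(O[Si](C(C)C)(C(C)C)C(C)C)cc1C/C=C(\C)C(C(=O)C[C@@]1(C)CCC[C@@]1(C)C(=O)CC=C(C)C)S(=O)(=O)c1ccccc1
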